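**Strategy.** The route rests on a [3+3] construction of ring A (the 3-hydroxy-β-ring). The glycerol-like unit C2–C3(OH)–C4 comes, with its C3 configuration, from (R)-3-chloropropane-1,2-diol as its cyclic sulfate, and is stitched onto the C5–C6–C1 unit of a blocked isopropyl ketone. In one pot the methyl-bearing C5 opens the sulfate (bond C4–C5) and the gem-dimethyl carbon C1 closes the ring on the chloride (bond C2–C1); acid then strips the sulfate and the blocking ester. The precursors are an acyclic β-keto ester and a five-membered cyclic sulfate. The resulting hydroxy-trimethylcyclohexanone is carried by methylenation, ene reaction and a butenolide-lactol Wittig reaction to the C40 chain; ring B (the ε-ring) comes from (R)-α-ionone.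

Key step: step 3

Remark: carotenoid numbering is used for the target; compounds written without a descriptor at one centre are mixtures of epimers at a centre that is destroyed later.
Assumption: (R)-α-ionone (17) is bought enantiopure.

**Ring A and the C15 lactol**

Step 1
Reactants: 1 tert-butyl propanoate
Product: 2 tert-butyl 2,4-dimethyl-3-oxopentanoate (racemic)
Conditions: LiN(i-Pr)2 (2.1 equiv), 1 (2.1 equiv), THF, −78 °C; then i-PrCOCl (1.0 equiv), −78 → 0 °C
Reagents that add atoms: isobutyryl chloride, CC(C)C(Cl)=O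
Why: crossed Claisen-type C-acylation of an ester lithium enolate by an acid chloride, the second equivalent of enolate taking up the acidic proton of the product; the one stereocentre is racemic and is erased later.

Step 2
Reactants: 3 (R)-3-chloropropane-1,2-diol
Product: 5 (4R)-4-(chloromethyl)-1,3,2-dioxathiolane 2,2-dioxide, via cyclic sulfite 4 (not isolated)
Conditions: SOCl2, CH2Cl2, 40 °C; evaporate; then RuCl3·3H2O (0.5 mol %), NaIO4, MeCN/H2O, 0 °C
Reagents that add atoms: thionyl chloride, O=S(Cl)Cl; sodium periodate, [Na+].[O-]I(=O)(=O)=O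
Why: diol to cyclic sulfite followed by RuO4-catalysed oxidation to the cyclic sulfate, a standard activation of 1,2-diols in which no bond to the stereocentre is touched.

Step 3
Reactants: 2 tert-butyl 2,4-dimethyl-3-oxopentanoate; 5 (4R)-4-(chloromethyl)-1,3,2-dioxathiolane 2,2-dioxide
Product: 9 (4R)-4-hydroxy-2,2,6-trimethylcyclohexan-1-one (C6 epimers), via open-chain alkyl sulfate 6 (not isolated), via cyclohexyl sulfate 7 (not isolated), via β-keto acid 8 (not isolated)
Conditions: NaH, THF, 0 → 25 °C, then 5; LiN(i-Pr)2 (1.2 equiv), DMPU, −78 → 40 °C; then 3 M aq. H2SO4/THF, 25 → 65 °C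
Reagents that add atoms: none
Why: The sodium enolate of 2 (carbon C5, which becomes quaternary) opens cyclic sulfate 5 at its primary C–O carbon to give 6 (bond C4–C5), and LiN(i-Pr)2 then forms the only possible enolate of 6, at the isopropyl carbon C1, which displaces the primary chloride to give 7 (bond C2–C1). The closest known reaction types are the alkylation of stabilised carbanions by 1,2-diol cyclic sulfates and the intramolecular alkylation of hindered ketone enolates by ω-halides. The single ring closure is a 6-(enolendo)-exo-tet C-alkylation, allowed by the ring-closure rules for enolates, whereas attack of C1 on the sulfate-bearing carbon would be a disfavoured 5-(enolendo)-exo-tet process on a secondary carbon with an anionic leaving group. The only lasting stereocentre, C3, is not made but carried over from 3: no bond to it is broken, and the order sulfate carbon first, chloride second places the former CH2O carbon next to C5 and the CH2Cl carbon next to C1, which fixes 3R, while the ester-bearing C5 forms as both epimers and loses its configuration on decarboxylation. The selectivities needed are site order (cyclic sulfate far more reactive than C–Cl), C- over O-alkylation (sodium enolate in THF) and enolisation only at C1, the last secured by the tert-butyl ester that blocks C5 and so also shuts off cyclopropane formation. Aqueous acid finally hydrolyses the sulfate monoester with retention, cleaves the tert-butyl ester and decarboxylates β-keto acid 8 to 9.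

Step 4
Reactants: 9 (4R)-4-hydroxy-2,2,6-trimethylcyclohexan-1-one
Product: 10 (4R)-4-{[tert-butyl(dimethyl)silyl]oxy}-2,2,6-trimethylcyclohexan-1-one (C6 epimers)
Conditions: TBSCl, imidazole, DMF, 25 °C
Reagents that add atoms: tert-butyldimethylsilyl chloride, CC(C)(C)[Si](C)(C)Cl
Why: routine silylation of the unhindered secondary alcohol, which protects C3–OH through the Lewis-acid, oxidation and organometallic steps that follow.

Step 5
Reactants: 10 (4R)-4-{[tert-butyl(dimethyl)silyl]oxy}-2,2,6-trimethylcyclohexan-1-one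
Product: 11 tert-butyl(dimethyl){[(1R)-3,3,5-trimethyl-4-methylidenecyclohexyl]oxy}silane (C5 epimers)
Conditions: Ph3PCH3Br, KOtBu, toluene, 90 °C
Reagents that add atoms: methyltriphenylphosphonium bromide, [Br-].C[P+](c1ccccc1)(c1ccccc1)c1ccccc1
Why: Wittig methylenation, which should work on 2,2,6-trisubstituted cyclohexanones at elevated temperature; it installs C7, and epimerisation next to the carbonyl is harmless.

Step 6
Reactants: 11 tert-butyl(dimethyl){[(1R)-3,3,5-trimethyl-4-methylidenecyclohexyl]oxy}silane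
Product: 12 2-[(4R)-4-{[tert-butyl(dimethyl)silyl]oxy}-2,6,6-trimethylcyclohex-1-en-1-yl]ethan-1-ol
Conditions: (CH2O)n, Me2AlCl (2 equiv), CH2Cl2, −78 → 0 °C
Reagents that add atoms: formaldehyde (as paraformaldehyde), C=O
Why: Lewis-acid-promoted carbonyl-ene reaction of a 1,1-disubstituted alkene: the only allylic hydrogen is on C5 (C1 is quaternary), so C7–C8 forms and the double bond moves regiospecifically to C5=C6, both C5 epimers converging on one product.

Step 7
Reactants: 12 2-[(4R)-4-{[tert-butyl(dimethyl)silyl]oxy}-2,6,6-trimethylcyclohex-1-en-1-yl]ethan-1-ol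
Product: 13 [(4R)-4-{[tert-butyl(dimethyl)silyl]oxy}-2,6,6-trimethylcyclohex-1-en-1-yl]acetaldehyde
Conditions: Dess–Martin periodinane, pyridine, CH2Cl2, 0 °C
Reagents that add atoms: none
Why: Dess–Martin oxidation under buffered conditions should give the β,γ-unsaturated aldehyde without moving the tetrasubstituted double bond into conjugation.

Step 8
Reactants: 13 [(4R)-4-{[tert-butyl(dimethyl)silyl]oxy}-2,6,6-trimethylcyclohex-1-en-1-yl]acetaldehyde; 14 4-bromofuran-2(5H)-one
Product: 15 4-{2-[(4R)-4-{[tert-butyl(dimethyl)silyl]oxy}-2,6,6-trimethylcyclohex-1-en-1-yl]-1-hydroxyethyl}furan-2(5H)-one (carbinol epimers)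
Conditions: CrCl2 (4 equiv), NiCl2 (2 mol %), DMF, 25 °C
Reagents that add atoms: none
Why: Nozaki–Hiyama–Kishi coupling of an activated β-bromo-enoate with an aldehyde forms C8–C9 chemoselectively; the new C8 carbinol centre is formed without control and is oxidised away in step 21.

Step 9
Reactants: 15 the butenolide carbinol of step 8
Product: 16 4-{2-[(4R)-4-{[tert-butyl(dimethyl)silyl]oxy}-2,6,6-trimethylcyclohex-1-en-1-yl]-1-hydroxyethyl}-2,5-dihydrofuran-2-ol (epimer mixture)
Conditions: i-Bu2AlH (2.3 equiv), CH2Cl2, −78 °C; Rochelle salt work-up; used crude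
Reagents that add atoms: none
Why: low-temperature DIBAL reduction of an unsaturated lactone stops at the lactol, a masked (Z)-4-hydroxy-enal in which the ring holds C19 cis to C11; the anomeric centre is lost in step 19.

**Ring B and the C25 phosphonium salt**

Step 10
Reactants: 17 (R)-α-ionone
Product: 18 ethyl (2E,4E)-3-methyl-5-[(1R)-2,6,6-trimethylcyclohex-2-en-1-yl]penta-2,4-dienoate
Conditions: (EtO)2P(O)CH2CO2Et (1.3 equiv), NaH (1.2 equiv), THF, 0 → 50 °C; chromatography
Reagents that add atoms: triethyl phosphonoacetate, CCOC(=O)CP(=O)(OCC)OCC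
Why: Horner–Wadsworth–Emmons olefination of the methyl ketone, expected to favour the 2E ester (the 2Z isomer is removed); the stabilised phosphonate anion is too weak a base to epimerise C6′.

Step 11
Reactants: 18 the dienoate of step 10
Product: 19 ethyl (2E,4E)-3-methyl-5-[(1R)-2,6,6-trimethyl-4-oxocyclohex-2-en-1-yl]penta-2,4-dienoate
Conditions: Rh2(cap)4 (dirhodium tetrakis(caprolactamate), 1 mol %), t-BuOOH, K2CO3, CH2Cl2, 25 °C
Reagents that add atoms: tert-butyl hydroperoxide, CC(C)(C)OO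
Why: catalytic allylic C–H oxidation of the cyclohexene at its only ring allylic methylene (C3′) gives the enone; the electron-poor dienoate and the hindered C6′–H should be spared.

Step 12
Reactants: 19 the keto ester of step 11
Product: 20 ethyl (2E,4E)-5-[(1R,4R)-4-hydroxy-2,6,6-trimethylcyclohex-2-en-1-yl]-3-methylpenta-2,4-dienoate
Conditions: (S)-2-methyl-CBS-oxazaborolidine (0.3 equiv), catecholborane, toluene, −78 °C
Reagents that add atoms: none
Why: CBS reduction under reagent control: the enone C=C side acts as the large group, so the (S)-catalyst should give the 3′R carbinol (OH trans to the side chain), and the ester is inert to catecholborane.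

Step 13
Reactants: 20 the hydroxy ester of step 12
Product: 21 (2E,4E)-5-[(1R,4R)-4-hydroxy-2,6,6-trimethylcyclohex-2-en-1-yl]-3-methylpenta-2,4-dien-1-ol
Conditions: i-Bu2AlH (3.5 equiv), CH2Cl2, −78 °C
Reagents that add atoms: none
Why: DIBAL 1,2-reduction of the dienoate to the primary dienylic alcohol without touching a stereocentre.

Step 14
Reactants: 21 the diol of step 13
Product: 22 [(2E,4E)-5-[(1R,4R)-4-hydroxy-2,6,6-trimethylcyclohex-2-en-1-yl]-3-methylpenta-2,4-dien-1-yl](triphenyl)phosphonium bromide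
Conditions: PPh3·HBr, MeOH, 0 → 20 °C; crystallisation
Reagents that add atoms: triphenylphosphine hydrobromide, [Br-].c1ccccc1[PH+](c1ccccc1)c1ccccc1
Why: acid-mediated substitution of the easily ionised primary dienylic alcohol by PPh3, the standard entry to carotenoid C15 Wittig salts; the less ionisable ring allylic alcohol should survive at low temperature.

Step 15
Reactants: 22 the C15 phosphonium bromide; 23 (2E,4E,6E)-2,7-dimethylocta-2,4,6-trienedial
Product: 26 (2E,4E,6E,8E,10E,12E)-13-[(1R,4R)-4-hydroxy-2,6,6-trimethylcyclohex-2-en-1-yl]-2,7,11-trimethyltrideca-2,4,6,8,10,12-hexaenal, via C15 ylide 24 (not isolated), via 8Z isomer 25 (not isolated)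
Conditions: NaOMe, MeOH/CH2Cl2, 0 → 20 °C, 23 (2 equiv); then heptane, 90 °C, N2, dark
Reagents that add atoms: none
Why: Wittig reaction in which the excess of symmetrical dialdehyde favours mono-olefination; the new double bond forms as an E/Z mixture whose hindered Z isomer should equilibrate thermally to all-E.

Step 16
Reactants: 26 the C25 hydroxy aldehyde
Product: 27 (2E,4E,6E,8E,10E,12E)-13-[(1R,4R)-4-hydroxy-2,6,6-trimethylcyclohex-2-en-1-yl]-2,7,11-trimethyltrideca-2,4,6,8,10,12-hexaen-1-ol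
Conditions: NaBH4, EtOH/THF, 0 °C
Reagents that add atoms: none
Why: borohydride 1,2-reduction of the polyene aldehyde to the primary alcohol.

Step 17
Reactants: 27 the C25 diol
Product: 28 [(2E,4E,6E,8E,10E,12E)-13-[(1R,4R)-4-hydroxy-2,6,6-trimethylcyclohex-2-en-1-yl]-2,7,11-trimethyltrideca-2,4,6,8,10,12-hexaen-1-yl](triphenyl)phosphonium bromide
Conditions: PPh3·HBr, CH2Cl2/MeOH, 0 °C
Reagents that add atoms: triphenylphosphine hydrobromide, [Br-].c1ccccc1[PH+](c1ccccc1)c1ccccc1
Why: the same acid-mediated phosphonium formation as for retinol-type polyenols, PPh3 capturing the delocalised cation at the terminal carbon.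

Step 18
Reactants: 28 the C25 hydroxy phosphonium bromide
Product: 29 the 4-O-tert-butyldimethylsilyl ether of 28
Conditions: TBSCl, imidazole, DMF/CH2Cl2, 20 °C
Reagents that add atoms: tert-butyldimethylsilyl chloride, CC(C)(C)[Si](C)(C)Cl
Why: silylation of the ring allylic alcohol after all acidic steps, so that C3′–OH is masked for the acylation and oxidation at the end; imidazole is too weak a base to form the ylide.

**Assembly**

Step 19
Reactants: 16 the C15 lactol; 29 the silylated C25 phosphonium bromide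
Product: 32 (3R,3′R,6′R)-3,3′-bis{[tert-butyl(dimethyl)silyl]oxy}-7,8-dihydro-β,ε-carotene-8,19-diol (all-E; C8 epimers), via C25 ylide 30 (not isolated), via 11Z isomer 31 (not isolated)
Conditions: 29, NaN(SiMe3)2 (1.0 equiv), THF, −78 °C; 16 pre-treated with NaN(SiMe3)2 (2.0 equiv), −78 → 0 °C; then EtOAc/heptane, 70 °C, dark
Reagents that add atoms: none
Why: Wittig olefination of a lactol through its open (Z)-4-oxido-enal form, which frees C19–OH and keeps the ring-derived C9=C10 geometry; C11=C12 forms as an E/Z mixture and the hindered 11Z isomer should equilibrate thermally to E.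

Step 20
Reactants: 32 the C40 diol; 33 (2E)-oct-2-enoic acid
Product: 35 (3R,3′R,6′R)-3,3′-bis{[tert-butyl(dimethyl)silyl]oxy}-8-hydroxy-7,8-dihydro-β,ε-caroten-19-yl (2E)-oct-2-enoate (C8 epimers), via O-acylisourea 34 (not isolated)
Conditions: EDC·HCl (1.3 equiv), DMAP (0.1 equiv), 33 (1.2 equiv), CH2Cl2, −20 → 0 °C
Reagents that add atoms: none
Why: carbodiimide (Steglich-type) esterification, expected to be selective for the primary allylic C19–OH over the hindered secondary C8–OH.

Step 21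
Reactants: 35 the C19 ester
Product: 36 (3R,3′R,6′R)-3,3′-bis{[tert-butyl(dimethyl)silyl]oxy}-8-oxo-7,8-dihydro-β,ε-caroten-19-yl (2E)-oct-2-enoate
Conditions: MnO2 (activated, excess), CH2Cl2, 20 °C, dark
Reagents that add atoms: none
Why: MnO2 oxidation of the polyene-activated allylic alcohol to the enone removes the uncontrolled C8 centre, all other hydroxyl groups being silylated or acylated.

Step 22
Reactants: 36 the bis-silyl ether
Product: 37 (3R,3′R,6′R)-3,3′-dihydroxy-8-oxo-7,8-dihydro-β,ε-caroten-19-yl (2E)-oct-2-enoate (target)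
Conditions: HF·pyridine, pyridine, THF, 0 → 20 °C, dark
Reagents that add atoms: none
Why: buffered fluoride desilylation of both secondary silyl ethers, under which the allylic ester, the β,γ-unsaturated ketone and the acid-sensitive C3′ allylic alcohol should survive.

**Compound list**

1 | tert-butyl propanoate | CCC(=O)OC(C)(C)C | starting material
2 | tert-butyl 2,4-dimethyl-3-oxopentanoate (racemic) | CC(C)C(=O)C(C)C(=O)OC(C)(C)C | intermediate
3 | (R)-3-chloropropane-1,2-diol | OC[C@@H](O)CCl | starting material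
4 | (4R)-4-(chloromethyl)-1,3,2-dioxathiolane 2-oxide (sulfur epimers) | ClC[C@H]1COS(=O)O1 | intermediate (not isolated)
5 | (4R)-4-(chloromethyl)-1,3,2-dioxathiolane 2,2-dioxide | ClC[C@H]1COS(=O)(=O)O1 | intermediate
6 | sodium (2R)-4-(tert-butoxycarbonyl)-1-chloro-4,6-dimethyl-5-oxoheptan-2-yl sulfate (C4 epimers) | CC(C)C(=O)C(C)(C[C@H](CCl)OS(=O)(=O)[O-])C(=O)OC(C)(C)C.[Na+] | intermediate (not isolated)
7 | sodium (1S)-3-(tert-butoxycarbonyl)-3,5,5-trimethyl-4-oxocyclohexyl sulfate (C3 epimers) | CC(C)(C)OC(=O)C1(C)C[C@@H](OS(=O)(=O)[O-])CC(C)(C)C1=O.[Na+] | intermediate (not isolated)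
8 | (5S)-5-hydroxy-1,3,3-trimethyl-2-oxocyclohexane-1-carboxylic acid (C1 epimers) | OC(=O)C1(C)C[C@@H](O)CC(C)(C)C1=O | intermediate (not isolated)
9 | (4R)-4-hydroxy-2,2,6-trimethylcyclohexan-1-one (C6 epimers) | CC1C[C@@H](O)CC(C)(C)C1=O | intermediate
10 | (4R)-4-{[tert-butyl(dimethyl)silyl]oxy}-2,2,6-trimethylcyclohexan-1-one (C6 epimers) | CC1C[C@@H](O[Si](C)(C)C(C)(C)C)CC(C)(C)C1=O | intermediate
11 | tert-butyl(dimethyl){[(1R)-3,3,5-trimethyl-4-methylidenecyclohexyl]oxy}silane (C5 epimers) | C=C1C(C)C[C@@H](O[Si](C)(C)C(C)(C)C)CC1(C)C | intermediate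
12 | 2-[(4R)-4-{[tert-butyl(dimethyl)silyl]oxy}-2,6,6-trimethylcyclohex-1-en-1-yl]ethan-1-ol | OCCC1=C(C)C[C@@H](O[Si](C)(C)C(C)(C)C)CC1(C)C | intermediate
13 | [(4R)-4-{[tert-butyl(dimethyl)silyl]oxy}-2,6,6-trimethylcyclohex-1-en-1-yl]acetaldehyde | O=CCC1=C(C)C[C@@H](O[Si](C)(C)C(C)(C)C)CC1(C)C | intermediate
14 | 4-bromofuran-2(5H)-one | BrC1=CC(=O)OC1 | starting material
15 | 4-{2-[(4R)-4-{[tert-butyl(dimethyl)silyl]oxy}-2,6,6-trimethylcyclohex-1-en-1-yl]-1-hydroxyethyl}furan-2(5H)-one (carbinol epimers) | OC(CC1=C(C)C[C@@H](O[Si](C)(C)C(C)(C)C)CC1(C)C)C1=CC(=O)OC1 | intermediate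
16 | 4-{2-[(4R)-4-{[tert-butyl(dimethyl)silyl]oxy}-2,6,6-trimethylcyclohex-1-en-1-yl]-1-hydroxyethyl}-2,5-dihydrofuran-2-ol (epimer mixture) | OC(CC1=C(C)C[C@@H](O[Si](C)(C)C(C)(C)C)CC1(C)C)C1=CC(O)OC1 | intermediate
17 | (R)-α-ionone, (3E)-4-[(1R)-2,6,6-trimethylcyclohex-2-en-1-yl]but-3-en-2-one | CC(=O)/C=C/[C@H]1C(C)=CCCC1(C)C | starting material
18 | ethyl (2E,4E)-3-methyl-5-[(1R)-2,6,6-trimethylcyclohex-2-en-1-yl]penta-2,4-dienoate | CCOC(=O)/C=C(C)/C=C/[C@H]1C(C)=CCCC1(C)C | intermediate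
19 | ethyl (2E,4E)-3-methyl-5-[(1R)-2,6,6-trimethyl-4-oxocyclohex-2-en-1-yl]penta-2,4-dienoate | CCOC(=O)/C=C(C)/C=C/[C@H]1C(C)=CC(=O)CC1(C)C | intermediate
20 | ethyl (2E,4E)-5-[(1R,4R)-4-hydroxy-2,6,6-trimethylcyclohex-2-en-1-yl]-3-methylpenta-2,4-dienoate | CCOC(=O)/C=C(C)/C=C/[C@H]1C(C)=C[C@H](O)CC1(C)C | intermediate
21 | (2E,4E)-5-[(1R,4R)-4-hydroxy-2,6,6-trimethylcyclohex-2-en-1-yl]-3-methylpenta-2,4-dien-1-ol | OC/C=C(C)/C=C/[C@H]1C(C)=C[C@H](O)CC1(C)C | intermediate
22 | [(2E,4E)-5-[(1R,4R)-4-hydroxy-2,6,6-trimethylcyclohex-2-en-1-yl]-3-methylpenta-2,4-dien-1-yl](triphenyl)phosphonium bromide | c1ccccc1[P+](c1ccccc1)(c1ccccc1)C/C=C(C)/C=C/[C@H]1C(C)=C[C@H](O)CC1(C)C.[Br-] | intermediate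
23 | (2E,4E,6E)-2,7-dimethylocta-2,4,6-trienedial | O=C/C(C)=C/C=C/C=C(C)/C=O | starting material
24 | ylide of 22 | c1ccccc1P(c1ccccc1)(c1ccccc1)=C/C=C(C)/C=C/[C@H]1C(C)=C[C@H](O)CC1(C)C | intermediate (not isolated)
25 | (8Z)-isomer of 26 | O=C/C(C)=C/C=C/C=C(C)/C=C\C=C(C)\C=C\[C@H]1C(C)=C[C@H](O)CC1(C)C | intermediate (not isolated)
26 | (2E,4E,6E,8E,10E,12E)-13-[(1R,4R)-4-hydroxy-2,6,6-trimethylcyclohex-2-en-1-yl]-2,7,11-trimethyltrideca-2,4,6,8,10,12-hexaenal | O=C/C(C)=C/C=C/C=C(C)/C=C/C=C(C)/C=C/[C@H]1C(C)=C[C@H](O)CC1(C)C | intermediate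
27 | (2E,4E,6E,8E,10E,12E)-13-[(1R,4R)-4-hydroxy-2,6,6-trimethylcyclohex-2-en-1-yl]-2,7,11-trimethyltrideca-2,4,6,8,10,12-hexaen-1-ol | OC/C(C)=C/C=C/C=C(C)/C=C/C=C(C)/C=C/[C@H]1C(C)=C[C@H](O)CC1(C)C | intermediate
28 | [(2E,4E,6E,8E,10E,12E)-13-[(1R,4R)-4-hydroxy-2,6,6-trimethylcyclohex-2-en-1-yl]-2,7,11-trimethyltrideca-2,4,6,8,10,12-hexaen-1-yl](triphenyl)phosphonium bromide | c1ccccc1[P+](c1ccccc1)(c1ccccc1)C/C(C)=C/C=C/C=C(C)/C=C/C=C(C)/C=C/[C@H]1C(C)=C[C@H](O)CC1(C)C.[Br-] | intermediate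
29 | 4-O-tert-butyldimethylsilyl ether of 28 | c1ccccc1[P+](c1ccccc1)(c1ccccc1)C/C(C)=C/C=C/C=C(C)/C=C/C=C(C)/C=C/[C@H]1C(C)=C[C@H](O[Si](C)(C)C(C)(C)C)CC1(C)C.[Br-] | intermediate
30 | ylide of 29 | c1ccccc1P(c1ccccc1)(c1ccccc1)=C/C(C)=C/C=C/C=C(C)/C=C/C=C(C)/C=C/[C@H]1C(C)=C[C@H](O[Si](C)(C)C(C)(C)C)CC1(C)C | intermediate (not isolated)
31 | (11Z)-isomer of 32 | OC\C(=C/C=C\C(C)=C\C=C\C=C(C)\C=C\C=C(C)\C=C\[C@H]1C(C)=C[C@H](O[Si](C)(C)C(C)(C)C)CC1(C)C)C(O)CC1=C(C)C[C@@H](O[Si](C)(C)C(C)(C)C)CC1(C)C | intermediate (not isolated)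
32 | (3R,3′R,6′R)-3,3′-bis{[tert-butyl(dimethyl)silyl]oxy}-7,8-dihydro-β,ε-carotene-8,19-diol (all-E; C8 epimers) | OC\C(=C/C=C/C(C)=C/C=C/C=C(C)/C=C/C=C(C)/C=C/[C@H]1C(C)=C[C@H](O[Si](C)(C)C(C)(C)C)CC1(C)C)C(O)CC1=C(C)C[C@@H](O[Si](C)(C)C(C)(C)C)CC1(C)C | intermediate
33 | (2E)-oct-2-enoic acid | CCCCC/C=C/C(=O)O | starting material
34 | O-[(2E)-oct-2-enoyl]-N-ethyl-N′-[3-(dimethylamino)propyl]isourea | CCCCC/C=C/C(=O)OC(=NCC)NCCCN(C)C | intermediate (not isolated)
35 | (3R,3′R,6′R)-3,3′-bis{[tert-butyl(dimethyl)silyl]oxy}-8-hydroxy-7,8-dihydro-β,ε-caroten-19-yl (2E)-oct-2-enoate (C8 epimers) | CCCCC/C=C/C(=O)OC\C(=C/C=C/C(C)=C/C=C/C=C(C)/C=C/C=C(C)/C=C/[C@H]1C(C)=C[C@H](O[Si](C)(C)C(C)(C)C)CC1(C)C)C(O)CC1=C(C)C[C@@H](O[Si](C)(C)C(C)(C)C)CC1(C)C | intermediate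
36 | (3R,3′R,6′R)-3,3′-bis{[tert-butyl(dimethyl)silyl]oxy}-8-oxo-7,8-dihydro-β,ε-caroten-19-yl (2E)-oct-2-enoate | CCCCC/C=C/C(=O)OC\C(=C/C=C/C(C)=C/C=C/C=C(C)/C=C/C=C(C)/C=C/[C@H]1C(C)=C[C@H](O[Si](C)(C)C(C)(C)C)CC1(C)C)C(=O)CC1=C(C)C[C@@H](O[Si](C)(C)C(C)(C)C)CC1(C)C | intermediate
37 | (3R,3′R,6′R)-3,3′-dihydroxy-8-oxo-7,8-dihydro-β,ε-caroten-19-yl (2E)-oct-2-enoate | CCCCC/C=C/C(=O)OC\C(=C/C=C/C(C)=C/C=C/C=C(C)/C=C/C=C(C)/C=C/[C@H]1C(C)=C[C@H](O)CC1(C)C)C(=O)CC1=C(C)C[C@@H](O)CC1(C)C | target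

**Totals**

Total step count: 22. Longest linear sequence: 13 steps (17 → 37, steps 10–18 and 19–22).

**Steps most likely to fail**

Step 3. What may go wrong: O-alkylation of the hindered enolate by the cyclic sulfate in the first stage, or a ring closure on the primary chloride that is slower than decomposition of the ketone enolate. Fallback: it sets out from no numbered compound but replaces 1–8, and comes back to the route at 9. Commercial 2,6,6-trimethylcyclohex-2-ene-1,4-dione F1 is reduced at its C=C bond by fermenting baker's yeast to (6R)-2,2,6-trimethylcyclohexane-1,4-dione F2. The unhindered C4 carbonyl of F2 is then reduced (a levodione-type ketoreductase with cofactor recycling, or H2 over Raney Ni) to (4R,6R)-4-hydroxy-2,2,6-trimethylcyclohexanone, the 6R epimer of 9.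

Step 8. What may go wrong: ring opening by β-elimination of the 4-chromio-butenolide, or sluggish activation of the vinyl bromide. Fallback: it sets out from 14 and 13 and comes back at 15. Compound 14 is silylated (i-Pr3SiOTf, Et3N, CH2Cl2) to 4-bromo-2-(triisopropylsilyloxy)furan F3. Bromine–lithium exchange (n-BuLi, THF, −78 °C) and addition to 13 should give the furyl carbinol 1-{5-[(triisopropylsilyl)oxy]furan-3-yl}-2-[(4R)-4-{[tert-butyl(dimethyl)silyl]oxy}-2,6,6-trimethylcyclohex-1-en-1-yl]ethan-1-ol F4. Dilute aqueous HCl in THF then hydrolyses the silyloxyfuran to butenolide 15.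

Step 19. What may go wrong: dehydration of the lactol to the 3-substituted furan, consumption of the ylide by the two hydroxyl groups, or γ-deprotonation of the open hydroxy-enal. Fallback: it sets out from 15 and comes back at 35, avoiding the lactol and installing the ester before the olefination.
- Compound 15 is silylated (Et3SiCl, imidazole) to the triethylsilyl ether of 15 F5.
- The lactone is opened with MeNH(OMe)·HCl/AlMe3 to the (E)-γ-hydroxy Weinreb amide F6.
- Its primary alcohol is esterified with 33 (EDC·HCl, DMAP) to the Weinreb amide octenoate F7.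
- Cp2Zr(H)Cl reduces the amide chemoselectively to the (E)-4-acyloxy-enal F8.
- Wittig reaction with ylide 30 and thermal Z → E equilibration give the 8-O-triethylsilyl ether of 35 F9.
- PPTS in MeOH/CH2Cl2 removes the triethylsilyl group selectively to give 35.

Further compounds
F1 | step 3 | 2,6,6-trimethylcyclohex-2-ene-1,4-dione (commercial) | CC1=CC(=O)CC(C)(C)C1=O
F2 | step 3 | (6R)-2,2,6-trimethylcyclohexane-1,4-dione | C[C@@H]1CC(=O)CC(C)(C)C1=O
F3 | step 8 | 4-bromo-2-(triisopropylsilyloxy)furan | CC(C)[Si](Oc1cc(Br)co1)(C(C)C)C(C)C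
F4 | step 8 | 1-{5-[(triisopropylsilyl)oxy]furan-3-yl}-2-[(4R)-4-{[tert-butyl(dimethyl)silyl]oxy}-2,6,6-trimethylcyclohex-1-en-1-yl]ethan-1-ol | OC(CC1=C(C)C[C@@H](O[Si](C)(C)C(C)(C)C)CC1(C)C)c1coc(O[Si](C(C)C)(C(C)C)C(C)C)c1
F5 | step 19 | triethylsilyl ether of 15 | CC[Si](CC)(CC)OC(CC1=C(C)C[C@@H](O[Si](C)(C)C(C)(C)C)CC1(C)C)C1=CC(=O)OC1
F6 | step 19 | (E)-γ-hydroxy Weinreb amide | CON(C)C(=O)\C=C(/CO)C(O[Si](CC)(CC)CC)CC1=C(C)C[C@@H](O[Si](C)(C)C(C)(C)C)CC1(C)C
F7 | step 19 | Weinreb amide octenoate | CCCCC/C=C/C(=O)OC\C(=C/C(=O)N(C)OC)C(O[Si](CC)(CC)CC)CC1=C(C)C[C@@H](O[Si](C)(C)C(C)(C)C)CC1(C)C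
F8 | step 19 | (E)-4-acyloxy-enal | CCCCC/C=C/C(=O)OC\C(=C/C=O)C(O[Si](CC)(CC)CC)CC1=C(C)C[C@@H](O[Si](C)(C)C(C)(C)C)CC1(C)C
F9 | step 19 | 8-O-triethylsilyl ether of 35 | CCCCC/C=C/C(=O)OC\C(=C/C=C/C(C)=C/C=C/C=C(C)/C=C/C=C(C)/C=C/[C@H]1C(C)=C[C@H](O[Si](C)(C)C(C)(C)C)CC1(C)C)C(O[Si](CC)(CC)CC)CC1=C(C)C[C@@H](O[Si](C)(C)C(C)(C)C)CC1(C)C
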